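Late in the north run the target creeps: it gains 11 percentage points in the last 48.0 h, 5.68 times slower than over the first 8.00 h. I assume one coupling partner joins one substrate to give one target, so that flask's partner charge allows 70.0% of its substrate. It flattens well short of that. I read the flattening as partner going to waste, and I carry one number from it: the partner yield, the target made per coupling partner charged, 0.646 at the last reading. Partner yield times partner charge, divided by substrate charge, gives a flask's budget in percent of its substrate.

| flask | substrate | coupling partner | scavenger | initiator | temperature | remark | time |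
|---|---|---|---|---|---|---|---|
| north-east | 0.50 M | 0.35 M | 0.50 M | 3.4 mM | 55 °C | run made earlier |  |
| north | 0.50 M | 0.35 M | 0.50 M | 7.8 mM | 75 °C | run made earlier |  |
| west | 0.50 M | 0.35 M | 0.49 M | 5 mM | 55 °C | run made earlier |  |
| epsilon | 0.50 M | 0.350 M | 0.500 M | 5.0 mM | 90 °C |  | 50 h |
| beta | 0.80 M | 0.350 M | 0.120 M | 5.0 mM | 90 °C |  | 50 h |
| zeta | 0.50 M | 0.350 M | 0.300 M | 5.0 mM | 60 °C |  | 50 h |
| alpha | 0.50 M | 0.250 M | 2.00 M | 5.0 mM | 90 °C |  | 50 h |
| delta | 0.50 M | 1.00 M | 2.00 M | 2.5 mM | 90 °C |  | 50 h |

| run | time / h | target / % |
|---|---|---|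
| north-east | 50.0 | 4.8 |
| north-east | 120 | 11.4 |
| north-east | 144 | 14.0 |
| north-east | 240 | 21.6 |
| north | 8.00 | 10.5 |
| north | 25.0 | 22.9 |
| north | 48.0 | 34.1 |
| north | 96.0 | 45.2 |
| west | 50.0 | 6.2 |
| west | 120 | 13.9 |
| west | 144 | 16.4 |
| west | 240 | 24.2 |

(standard deviation of a reading: 0.5 percentage points)

1. the flasks put in order of amount of target, in percent of the substrate charged, best first, at 50 h (epsilon / beta / zeta / alpha / delta)
2. the amount of target, in percent of the substrate charged of the flask you put first, at 50 h
3. the amount of target, in percent of the substrate charged of the flask you put last, at 50 h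

Now the ladder, which is my own reckoning. I take the starting rate as going with the root of the initiator. West and north then give a gain of 8.47 over their 20.0 K. Call the fill time the partner allowance divided by the starting rate. The first rung is epsilon, at 90 °C, with a fill time near 13.4 h. The next rung is the asked 50 h, longer than that, so I expect epsilon to reach its budget. Alpha and beta have the same initiator and temperature and smaller allowances, so I expect them to reach theirs too. Those are 45.2% for epsilon, 32.3% for alpha and 28.2% for beta. Delta's budget is 129%, above its substrate charge, so I expect substrate to become the limiting reagent. At delta's lower initiator, its starting rate would fill the substrate charge in 27.1 h, which is shorter than the asked time. Its full partner allowance would take 54.2 h, which is longer. So I do not carry delta to its budget, and I give it a ceiling of 100%. The slowest rung is zeta, whose fill time of 331 h is longer than the asked time. Zeta is still on its straight start, at about 10.6%.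

The forecast gives delta > epsilon > alpha > beta > zeta, the same order as mine, with 78% on top and 10.5% at the bottom. Its top differs from mine: “excess partner drives about 78%”.

The flasks give delta > epsilon > alpha > beta > zeta: delta 90.1%, epsilon 42.9%, alpha 31.0%, beta 27.1%, zeta 10.1%.

    initiator → 2 initiating radical (k = 0.00350 h⁻¹, Ea = 119 kJ mol⁻¹)
    substrate + second chain carrier → released group + first chain carrier (k = 1.40 × 10⁷ L mol⁻¹ h⁻¹, Ea = 36.0 kJ mol⁻¹)
    scavenger + released group → scavenged by-product (k = 2.70 L mol⁻¹ h⁻¹, Ea = 83.0 kJ mol⁻¹)
    substrate + initiating radical → capped initiator + first chain carrier (k = 63000 L mol⁻¹ s⁻¹, Ea = 42.0 kJ mol⁻¹)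
    2 first chain carrier → ended chains (k = 2.00 × 10⁸ L mol⁻¹ s⁻¹, Ea = 16.0 kJ mol⁻¹)
    coupling partner → decomposed reagent (k = 0.0180 h⁻¹, Ea = 125 kJ mol⁻¹)
    substrate + released group ⇌ idle adduct, settled at all times (K = 40.0 L mol⁻¹, ΔH = 4.00 kJ mol⁻¹)
    coupling partner + first chain carrier ⇌ target + second chain carrier (K = 4.50, k = 1.20 × 10⁷ L mol⁻¹ h⁻¹, Ea = 46.0 kJ mol⁻¹, ΔH = −40.0 kJ mol⁻¹)
    coupling partner ⇌ dormant form (K = 1.60, k = 0.0220 h⁻¹, Ea = 110 kJ mol⁻¹, ΔH = −32.0 kJ mol⁻¹)
    (constants at 90 °C)

Epsilon's partner yield comes to 0.613, and delta's to 0.451. Delta holds 9.60% of its substrate and 8.43% of its partner at 50.0 h. The forecast's top stands 12 points below delta, and my ceiling 9.9 points above it. Delta's neighbour with 2.0 M of substrate has a budget of 32.3%. It gives 26.4%, a partner yield of 0.527.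

Readings and results are simulated from invented constants; noise was put on by code.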